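## Structural features

The target is an 8-O-4′ neolignan in its 7-oxo form. Ring A (4-hydroxy-3,5-dimethoxyphenyl) is joined through the aryl ketone carbon C7 to a three-carbon chain C7–C8–C9, C9 is a free hydroxymethyl group, and C8 carries an ether oxygen to C4′ of ring B, a 2-methoxyphenyl ring whose C1′ bears a 3-hydroxypropyl chain. C8 (R) is the only stereocentre, so nothing stands next to it in the target, although in the synthetic intermediates it is flanked by a temporary stereocentre at C7. C8 is at once α to the ketone, α to an aryloxy group and β to a hydroxyl, so it can epimerise through the enol, lose formaldehyde by retro-aldol cleavage or eliminate under base. The syringyl phenol is easily oxidised, and two primary alcohols must be told apart from the C7 oxygen when the ketone is made. The difficulty is therefore one of order and not of size: a secondary alkyl aryl ether has to be forged at a crowded carbon with secure absolute configuration, and the C7 carbonyl may appear only when no basic or strongly acidic operation is left. The key step exploits the substitution pattern of ring B: the oxygen on C8 sits on C4′, para to the chain-bearing C1′ and ortho to the methoxy group on C3′. With the chain masked as a formyl group, C4′ becomes an SNAr-active carbon bearing fluoride, and C8 can enter as a configurationally stable carbinol oxygen whose C–O bond is never broken.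

## Logic of the disconnections

**14 back to 13.** No skeletal bond is cut; the C7 carbonyl is traced back to a C7 carbinol (C7–H and O–H restored). The reason is that C8 is configurationally safe only while C7 is sp3, so the ketone is left to the last operation. The gain is that every earlier intermediate is a non-enolisable ether or polyol. The demand is an oxidant that takes the benzylic alcohol para to the free ring A phenol, spares two primary alcohols and works without base.

**13 back to 12 and 11.** The terminal carbinol of the ring B chain is traced back to an ethyl ester, the saturated chain to a Cα′=Cβ′ double bond, and the ring A phenol and the C7 hydroxyl to their benzyl ethers (two O–CH2Ph bonds restored). One hydrogenation then does three jobs and one hydride reduction finishes the chain. The gain is that 11 carries only robust ethers and a conjugated ester. The demand is that hydrogenolysis stops at the O–CH2Ph bonds and does not go on to break the benzylic C7–O bond.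

**11 back to 10.** The C9 hydroxyl is traced back to its trityl ether (O–CPh3 bond restored). The trityl group is needed only to single out the C8 hydroxyl in the key step. It is taken off here, while the phenol and the C7 oxygen are still benzylated, so that acid never meets a para-hydroxybenzylic alcohol. The demand is an acid mild enough to leave the electron-rich C7 benzylic ether alone.

**10 back to 8 and 9.** The Cα′=Cβ′ bond of the ring B side chain is cut. This returns the formyl group that the key step needs as its activating group and supplies two of the three chain carbons from a commodity phosphonate. The demand is E-selective olefination under a base too weak to harm anything else; with C7 still an ether carbon, 8 has no base-labile site.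

**8 back to 6 and 7 (key disconnection).** The O–C4′(aryl) bond is cut, with the oxygen staying on C8. Cutting on the aryl side of the oxygen means the stereocentre is never a reacting carbon, so the configuration of 6 is transferred unchanged. The gain is large: ring B becomes a bought fluoroarene and all stereochemistry rests in one acyclic carbinol. The demand is that 6 offers exactly one nucleophilic oxygen, that its protecting groups cannot migrate to an alkoxide, and that the alkoxide attacks the fluorine-bearing carbon rather than being lost to the formyl group.

**6 back to 5.** The O–CPh3 bond at C9 is cut. A primary-selective, base-inert, non-migrating group is required, and a trityl ether is the simplest one that can be put on a 1,2-diol without touching the secondary hydroxyl. The demand is steric discrimination between C9–OH and C8–OH.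

**5 back to 4 and 3.** The C7–O(benzyl) bond is cut and the C8 hydroxyl and C7 oxygen are traced back to an epoxide, then to the C7=C8 double bond of an E allylic alcohol. This reduces both oxygenated carbons to one alkene and puts the absolute configuration of C8 in the hands of a reagent-controlled epoxidation. The demand is face selectivity in the epoxidation and attack of the oxygen nucleophile at the benzylic carbon of a labile, electron-rich epoxide. For that reason 4 is opened in the flask in which it is made.

**3 back to 2 and 1.** The allylic alcohol is traced back to a cinnamate ester and the two O–benzyl bonds are cut. This leads to a bought hydroxycinnamic acid that already holds all of ring A and C7–C9. The demand is clean 1,2-reduction of the conjugated ester.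

## Other disconnections considered

**Alternative 1:** The cut removes the C8–O(aryl) and C8–C9 bonds together. This leaves a ring A diazoketone A1, a ring B phenol A2 with its side-chain alcohol silylated, and formaldehyde A3.

- Forward key step: Rh2(OAc)4 (divalent rhodium) would turn A1 into a carbene, the phenolic oxygen of A2 would capture it as an oxonium ylide or its enol, and a chiral BINOL-derived phosphoric acid would steer A3 onto the enol carbon before the 1,2-proton shift. The product would be A4, the bis-silyl ether of the target, with C8 set in the same event.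
- In its favour: it is the shortest conceivable assembly, fully convergent, made at the ketone oxidation level with no redox traffic at C7 and no stoichiometric chiral reagent. On step economy and convergence it is clearly better than the chosen plan.
- Against it here: simple O–H insertion (proton shift before trapping) and ortho C–H functionalisation of the electron-rich phenol compete. Enantiofacial control over an acyclic aryloxy enol with the smallest possible electrophile is not assured for this partner set. The stereocentre is born α to the ketone under acid catalysis, in its most labile state, and must then survive a double desilylation. A1 is a diazo compound and A3 has to be used as the monomer, both of which weigh on safety.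
- Comparison: structurally both plans end at the same compound. Mechanistically the chosen plan spreads the risk over two well-understood events (reagent-controlled epoxidation, then an SNAr that does not touch the stereocentre), whereas Alternative 1 concentrates it in one multicomponent step. The chosen plan keeps C8 as a non-enolisable carbinol until the final neutral oxidation, and this is the point on which it is the safer of the two.

**Alternative 2:** The strategic bond is the C7–H bond. A racemic α-aryloxy β-keto ester A5 would be assembled by phenoxide displacement at an activated, racemic carbon.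

- Forward key step: RuCl(p-cymene)(TsDPEN) (divalent ruthenium) with HCO2H and Et3N would reduce the C7 ketone of A5 while C8 racemises through the enol, giving the syn hydroxy ester A6. Reduction of both esters and debenzylation would give the threo tetraol A7, the C7 epimer of 13, and the same final oxidation would follow.
- In its favour: the aryl ether is made at a carbon with no stereochemical stake, so the hindered etherification of the chosen plan is avoided, and on this point it is better. The chiral information is catalytic, C9 and the ring B chain both arrive as esters and are reduced together, and no protecting group is needed at C9. The step count would be lower, roughly seven.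
- Against it here: the syn/anti outcome and the enantioselectivity for an α-aryloxy substrate with an ortho-methoxy aryloxy group are not assured, and the method depends on racemisation outrunning reduction. C7 is set only to be erased. A6 keeps an acidic C8–H next to the ester until the reduction is done.
- Comparison: the endgame is equal (A7 and 13 differ only at the carbon that is oxidised). Alternative 2 is better on step economy and on ease of ether formation. The chosen plan is better on predictability of absolute configuration, because an E-disubstituted allylic alcohol is the best-behaved substrate class for its asymmetric step.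

**Alternative 3:** The cut is the C7–C8 bond. It leaves the (S)-4-benzyloxazolidinone aryloxyacetyl imide A8, in which the ether to ring B already exists, and O-silyl syringaldehyde A9.

- Forward key step: the dibutylboron (Z)-enolate of A8 (Bu2BOTf, iPr2NEt) would add to A9 through a closed chair transition state to give the syn aldol adduct A10. Reductive removal of the auxiliary and desilylation would lead to A7, which converges on the same final oxidation.
- In its favour: the C8–O bond is made trivially by alkylating a phenol with a haloacetate. The aldol is highly predictable, and the covalently bound auxiliary allows diastereomers to be purified, so stereochemical purity can be upgraded more easily than an enantiomeric shortfall of an epoxidation. On these two points it is the equal or the better of the chosen plan. Its length would be similar or slightly shorter.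
- Against it here: it needs a stoichiometric auxiliary and boron triflate. A9 is an electron-rich, sluggish electrophile whose aldolate is prone to retro-aldol cleavage. C7 is again created and destroyed, and two silyl ethers add protecting-group steps.
- Comparison: the chosen plan uses a catalytic source of chirality and needs no auxiliary attachment and removal, while Alternative 3 avoids the sterically demanding SNAr. Both rely on the same last-step oxidation of a phenolic benzylic alcohol.

Key step: step 5

Remark on the chemistry: C7, C8 and C9 denote the benzylic, aryloxy-bearing and hydroxymethyl carbons, ring A is the syringyl ring and ring B the 2-methoxyphenoxy ring. The target is the 8R enantiomer, which is consistent with the (7S,8R) carbinol 6 and with an epoxidation controlled by D-(−)-diethyl tartrate, so no structure needed correction. The configuration at C7 of the intermediates is taken to be immaterial because C7 ends as a carbonyl carbon.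

## Route

Step 1
Reactants: 1 sinapic acid
Product: 2 benzyl (E)-3-[4-(benzyloxy)-3,5-dimethoxyphenyl]prop-2-enoate
Conditions: BnBr (2.4 equiv), K2CO3, DMF, 60 °C
Reagents that add atoms: benzyl bromide, BrCc1ccccc1
Why: Double O-alkylation (Williamson ether synthesis at the phenoxide, alkylation of the carboxylate) protects the phenol and turns the acid into an ester ready for reduction in one operation.

Step 2
Reactants: 2 benzyl (E)-3-[4-(benzyloxy)-3,5-dimethoxyphenyl]prop-2-enoate
Product: 3 (E)-3-[4-(benzyloxy)-3,5-dimethoxyphenyl]prop-2-en-1-ol
Conditions: iBu2AlH (3 equiv), CH2Cl2, −78 → 0 °C; aq. KNaC4H4O6 (potassium sodium tartrate)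
Reagents that add atoms: none
Why: 1,2-Reduction of an α,β-unsaturated ester by iBu2AlH should give the E allylic alcohol without touching the alkene or the aryl benzyl ether; the ester benzyl group leaves as benzyl alcohol and is removed.

Step 3
Reactants: 3 (E)-3-[4-(benzyloxy)-3,5-dimethoxyphenyl]prop-2-en-1-ol
Product: 5 (2R,3S)-3-(benzyloxy)-3-[4-(benzyloxy)-3,5-dimethoxyphenyl]propane-1,2-diol, via epoxy alcohol 4 (not isolated)
Conditions: Ti(OiPr)4 (10 mol%), D-(−)-diethyl tartrate (12 mol%), tBuOOH (1.3 equiv, decane), 4 Å MS, CH2Cl2, −20 °C; then BnOH (8 equiv), Ti(OiPr)4 (1.5 equiv), −20 °C → rt; aq. KNaC4H4O6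
Reagents that add atoms: tert-butyl hydroperoxide, CC(C)(C)OO; benzyl alcohol, OCc1ccccc1
Why: Sharpless asymmetric epoxidation of an E-disubstituted allylic alcohol: the tetravalent titanium tartrate complex from D-(−)-diethyl tartrate delivers oxygen to the alkene face that gives the (2R,3R)-epoxy alcohol 4, which fixes C8 as R. The labile electron-rich epoxide is opened in the same flask: excess Ti(OiPr)4 binds it as a bidentate epoxy alkoxide and benzyl alcohol attacks the benzylic carbon C7 with inversion (titanium-mediated regioselective opening of a 2,3-epoxy alcohol), giving the erythro diol. Any loss of stereospecificity at C7 would be harmless for the target, since C7 ends as a carbonyl and the C8–O bond is not touched.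

Step 4
Reactants: 5 (2R,3S)-3-(benzyloxy)-3-[4-(benzyloxy)-3,5-dimethoxyphenyl]propane-1,2-diol
Product: 6 (1S,2R)-1-(benzyloxy)-1-[4-(benzyloxy)-3,5-dimethoxyphenyl]-3-(trityloxy)propan-2-ol
Conditions: Ph3CCl (1.15 equiv), Et3N, DMAP (cat.), CH2Cl2, 0 °C → rt
Reagents that add atoms: trityl chloride, ClC(c1ccccc1)(c1ccccc1)c1ccccc1
Why: Tritylation through the trityl cation is selective for the primary C9 hydroxyl on steric grounds, so the C8 hydroxyl is left as the only free OH; a trityl ether cannot migrate to a neighbouring alkoxide in the next step, unlike a silyl or acyl group.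

Step 5
Reactants: 6 (1S,2R)-1-(benzyloxy)-1-[4-(benzyloxy)-3,5-dimethoxyphenyl]-3-(trityloxy)propan-2-ol; 7 4-fluoro-3-methoxybenzaldehyde
Product: 8 4-{[(1S,2R)-1-(benzyloxy)-1-[4-(benzyloxy)-3,5-dimethoxyphenyl]-3-(trityloxy)propan-2-yl]oxy}-3-methoxybenzaldehyde
Conditions: KN(SiMe3)2 (1.0 equiv), DMF–THF, −20 °C, 20 min; then 7 (1.3 equiv), 0 °C → rt
Reagents that add atoms: none
Why: The potassium alkoxide of 6, formed first with one equivalent of KN(SiMe3)2 so that no free amide base meets the aldehyde, adds to the fluorine-bearing carbon of 7 to give a Meisenheimer adduct whose charge is delocalised onto the para formyl group; loss of fluoride restores aromaticity and gives the alkyl aryl ether (addition–elimination SNAr). The closest known reaction type is the etherification of secondary alkoxides with 4-fluorobenzaldehydes in dipolar aprotic solvents. No ring is closed and no stereocentre is created: the C8–O bond of the carbinol is never broken, so the R configuration fixed in step 3 is carried over unchanged and C7 is untouched. The step needs O-arylation to win over carbonyl addition, which is secured because hemiacetal alkoxide formation is reversible whereas fluoride loss is not. It needs site selectivity on ring B, which is secured because only the fluorine-bearing carbon is para to the formyl group, the methoxy-bearing carbon being meta and unactivated. It needs a single nucleophilic oxygen, which is secured by the trityl ether at C9 and the benzyl ethers at C7 and on ring A, none of which can migrate. Elimination is excluded because C7 is an ether carbon, so the C8–H is not acidic and no enolate can form.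

Step 6
Reactants: 8 4-{[(1S,2R)-1-(benzyloxy)-1-[4-(benzyloxy)-3,5-dimethoxyphenyl]-3-(trityloxy)propan-2-yl]oxy}-3-methoxybenzaldehyde; 9 triethyl phosphonoacetate
Product: 10 ethyl (E)-3-(4-{[(1S,2R)-1-(benzyloxy)-1-[4-(benzyloxy)-3,5-dimethoxyphenyl]-3-(trityloxy)propan-2-yl]oxy}-3-methoxyphenyl)prop-2-enoate
Conditions: 9 (1.3 equiv), LiCl, DBU, MeCN–THF, rt
Reagents that add atoms: none
Why: Horner–Wadsworth–Emmons olefination in its mild LiCl/amine form (Masamune–Roush conditions) should give the E cinnamate from the stabilised phosphonate anion; nothing in 8 is base-labile because C8 has no acidifying neighbour, and no metal hydride base is needed.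

Step 7
Reactants: 10 ethyl (E)-3-(4-{[(1S,2R)-1-(benzyloxy)-1-[4-(benzyloxy)-3,5-dimethoxyphenyl]-3-(trityloxy)propan-2-yl]oxy}-3-methoxyphenyl)prop-2-enoate
Product: 11 ethyl (E)-3-(4-{[(1S,2R)-1-(benzyloxy)-1-[4-(benzyloxy)-3,5-dimethoxyphenyl]-3-hydroxypropan-2-yl]oxy}-3-methoxyphenyl)prop-2-enoate
Conditions: TsOH·H2O (0.1 equiv), EtOH–CH2Cl2, 0 °C → rt
Reagents that add atoms: none
Why: Acid-catalysed SN1 cleavage of the trityl ether through the trityl cation, which ethanol captures. It is placed here because the phenol and the C7 oxygen are still benzylated, so no para-hydroxybenzylic alcohol meets acid, and ethanol matches the ester so that transesterification cannot matter.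

Step 8
Reactants: 11 ethyl (E)-3-(4-{[(1S,2R)-1-(benzyloxy)-1-[4-(benzyloxy)-3,5-dimethoxyphenyl]-3-hydroxypropan-2-yl]oxy}-3-methoxyphenyl)prop-2-enoate
Product: 12 ethyl 3-(4-{[(1S,2R)-1,3-dihydroxy-1-(4-hydroxy-3,5-dimethoxyphenyl)propan-2-yl]oxy}-3-methoxyphenyl)propanoate
Conditions: H2 (1 atm), 10% Pd/C, EtOAc–EtOH (1:1), rt
Reagents that add atoms: none
Why: Heterogeneous hydrogenation saturates the cinnamate C=C and hydrogenolyses both O–CH2Ph bonds (the aryl benzyl ether and the C7 benzyl ether, cleaved on its unhindered PhCH2–O side). A neutral solvent and stopping at the end of hydrogen uptake should leave the C7–O and C8–O(aryl) bonds intact.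

Step 9
Reactants: 12 ethyl 3-(4-{[(1S,2R)-1,3-dihydroxy-1-(4-hydroxy-3,5-dimethoxyphenyl)propan-2-yl]oxy}-3-methoxyphenyl)propanoate
Product: 13 (1S,2R)-1-(4-hydroxy-3,5-dimethoxyphenyl)-2-[4-(3-hydroxypropyl)-2-methoxyphenoxy]propane-1,3-diol
Conditions: LiBH4 (4 equiv), THF, 0 → 45 °C; aq. NH4Cl
Reagents that add atoms: none
Why: Hydride reduction of a saturated ethyl ester by LiBH4, chosen over an aluminium hydride for safer handling; the phenol and the hydroxyls only consume hydride as their salts, and with C7 still a carbinol there is no acidic C8–H.

Step 10
Reactants: 13 (1S,2R)-1-(4-hydroxy-3,5-dimethoxyphenyl)-2-[4-(3-hydroxypropyl)-2-methoxyphenoxy]propane-1,3-diol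
Product: 14 (2R)-3-hydroxy-1-(4-hydroxy-3,5-dimethoxyphenyl)-2-[4-(3-hydroxypropyl)-2-methoxyphenoxy]propan-1-one
Conditions: DDQ (1.1 equiv), 1,4-dioxane (or EtOAc), rt, dark; filtration through silica, no basic wash
Reagents that add atoms: none
Why: Quinone dehydrogenation: DDQ abstracts hydride from the C7–H of the benzylic alcohol para to the free ring A phenol through a quinone methide type cation, and proton loss gives the aryl ketone. Primary alcohols and the non-phenolic ring B react far more slowly, both positions ortho to the phenol are blocked by methoxy groups, and the neutral to weakly acidic medium should leave the now enolisable C8 untouched.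

## Compound list

1 | sinapic acid | COc1cc(/C=C/C(=O)O)cc(OC)c1O | starting material
2 | benzyl (E)-3-[4-(benzyloxy)-3,5-dimethoxyphenyl]prop-2-enoate | COc1cc(/C=C/C(=O)OCc2ccccc2)cc(OC)c1OCc1ccccc1 | intermediate
3 | (E)-3-[4-(benzyloxy)-3,5-dimethoxyphenyl]prop-2-en-1-ol | COc1cc(/C=C/CO)cc(OC)c1OCc1ccccc1 | intermediate
4 | [(2R,3R)-3-[4-(benzyloxy)-3,5-dimethoxyphenyl]oxiran-2-yl]methanol | OC[C@H]1O[C@@H]1c1cc(OC)c(OCc2ccccc2)c(OC)c1 | intermediate
5 | (2R,3S)-3-(benzyloxy)-3-[4-(benzyloxy)-3,5-dimethoxyphenyl]propane-1,2-diol | O[C@H](CO)[C@@H](OCc1ccccc1)c1cc(OC)c(OCc2ccccc2)c(OC)c1 | intermediate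
6 | (1S,2R)-1-(benzyloxy)-1-[4-(benzyloxy)-3,5-dimethoxyphenyl]-3-(trityloxy)propan-2-ol | O[C@H](COC(c1ccccc1)(c1ccccc1)c1ccccc1)[C@@H](OCc1ccccc1)c1cc(OC)c(OCc2ccccc2)c(OC)c1 | intermediate
7 | 4-fluoro-3-methoxybenzaldehyde | COc1cc(C=O)ccc1F | starting material
8 | 4-{[(1S,2R)-1-(benzyloxy)-1-[4-(benzyloxy)-3,5-dimethoxyphenyl]-3-(trityloxy)propan-2-yl]oxy}-3-methoxybenzaldehyde | COc1cc(C=O)ccc1O[C@H](COC(c1ccccc1)(c1ccccc1)c1ccccc1)[C@@H](OCc1ccccc1)c1cc(OC)c(OCc2ccccc2)c(OC)c1 | intermediate
9 | triethyl phosphonoacetate | CCOC(=O)CP(=O)(OCC)OCC | starting material
10 | ethyl (E)-3-(4-{[(1S,2R)-1-(benzyloxy)-1-[4-(benzyloxy)-3,5-dimethoxyphenyl]-3-(trityloxy)propan-2-yl]oxy}-3-methoxyphenyl)prop-2-enoate | CCOC(=O)/C=C/c1ccc(O[C@H](COC(c2ccccc2)(c2ccccc2)c2ccccc2)[C@@H](OCc2ccccc2)c2cc(OC)c(OCc3ccccc3)c(OC)c2)c(OC)c1 | intermediate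
11 | ethyl (E)-3-(4-{[(1S,2R)-1-(benzyloxy)-1-[4-(benzyloxy)-3,5-dimethoxyphenyl]-3-hydroxypropan-2-yl]oxy}-3-methoxyphenyl)prop-2-enoate | CCOC(=O)/C=C/c1ccc(O[C@H](CO)[C@@H](OCc2ccccc2)c2cc(OC)c(OCc3ccccc3)c(OC)c2)c(OC)c1 | intermediate
12 | ethyl 3-(4-{[(1S,2R)-1,3-dihydroxy-1-(4-hydroxy-3,5-dimethoxyphenyl)propan-2-yl]oxy}-3-methoxyphenyl)propanoate | CCOC(=O)CCc1ccc(O[C@H](CO)[C@@H](O)c2cc(OC)c(O)c(OC)c2)c(OC)c1 | intermediate
13 | (1S,2R)-1-(4-hydroxy-3,5-dimethoxyphenyl)-2-[4-(3-hydroxypropyl)-2-methoxyphenoxy]propane-1,3-diol | COc1cc(CCCO)ccc1O[C@H](CO)[C@@H](O)c1cc(OC)c(O)c(OC)c1 | intermediate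
14 | (2R)-3-hydroxy-1-(4-hydroxy-3,5-dimethoxyphenyl)-2-[4-(3-hydroxypropyl)-2-methoxyphenoxy]propan-1-one | COc1cc(CCCO)ccc1O[C@H](CO)C(=O)c1cc(OC)c(O)c(OC)c1 | target

## Step count and least certain steps

Total step count: 10. Longest linear sequence: 10 steps (1 to 14); 7 and 9 are bought and used as such.

**Step 5 (key step).** The alkoxide of 6 is crowded by the trityloxymethyl and benzyloxybenzyl groups, and the electrophilic carbon has an ortho methoxy group. Substitution may therefore be slow, and reversible carbonyl addition followed by hydride transfer from the alkoxide to the formyl group, or attack of residual silylamide on the aldehyde, may consume the partners before the ether forms. Fallback: starting from 6, the same alkoxide would be arylated with 4-fluoro-3-methoxybenzonitrile F1. This electrophile has no carbonyl group and so tolerates heating, and should give the aryl ether nitrile F2. Partial reduction of F2 with iBu2AlH in toluene at −78 °C and hydrolysis of the aldimine on a buffered aqueous work-up would rejoin the route at 8.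

**Step 3.** The electron-rich benzylic epoxide may ionise before the titanium-bound benzyloxide is delivered. That could lead to rearrangement to carbonyl compounds or to capture of isopropoxide or hydroperoxide in place of benzyl alcohol. Background epoxidation outside the tartrate complex may also lower the enantiomeric purity at C8. Fallback: starting from 3, the alcohol would be tritylated first to give (E)-1-[4-(benzyloxy)-3,5-dimethoxyphenyl]-3-(trityloxy)prop-1-ene F3. A Shi epoxidation (D-fructose-derived ketone catalyst, KHSO5, K2CO3 buffer, MeCN–dimethoxymethane–H2O, 0 °C) under basic conditions should then give the (2R,3R)-epoxy trityl ether F4. Its solvolytic opening at the benzylic carbon in benzyl alcohol with a catalytic amount of pyridinium p-toluenesulfonate would rejoin the route at 6; a C7 epimer formed alongside would be carried through without harm.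

**Step 8.** Hydrogenolysis may not stop at the two O–CH2Ph bonds. The C7–O bond is itself benzylic, so over-reduction with loss of the C7 oxygen, or stalling at the hindered C7 benzyl ether, are both possible. Fallback: starting from 11, hydrogenation over Pd/C in the presence of NH4OAc, which suppresses cleavage of alkyl benzyl ethers much more than that of aryl benzyl ethers, would saturate the alkene and free only the phenol, giving the C7-O-benzyl phenol ester F5. LiBH4 reduction would give the C7-O-benzyl triol F6. DDQ in wet CH2Cl2 would then abstract hydride from C7 of this para-hydroxybenzylic ether; water would add to the resulting oxocarbenium ion and benzyl alcohol would be lost, so the C7 oxygen is unmasked oxidatively and the route is rejoined directly at 14.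

**Step 10.** Over-oxidation of the syringyl ring to quinone-type products may compete with dehydrogenation of the carbinol. Once the ketone exists, epimerisation at C8 or retro-aldol loss of formaldehyde may set in during work-up. Fallback: starting from 13, silylation with tBuMe2SiCl and imidazole at 0 °C would cap the phenol and both primary alcohols and leave the hindered C7 hydroxyl, giving the tris-silyl ether carbinol F7. Oxidation with Dess–Martin periodinane buffered by NaHCO3 would give the tris-silyl ether ketone F8, and desilylation with HF·pyridine in THF, an acidic and non-basic medium, would rejoin the route at 14.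

## Further compounds

F1 | step 5 | 4-fluoro-3-methoxybenzonitrile | COc1cc(C#N)ccc1F
F2 | step 5 | 4-{[(1S,2R)-1-(benzyloxy)-1-[4-(benzyloxy)-3,5-dimethoxyphenyl]-3-(trityloxy)propan-2-yl]oxy}-3-methoxybenzonitrile | COc1cc(C#N)ccc1O[C@H](COC(c1ccccc1)(c1ccccc1)c1ccccc1)[C@@H](OCc1ccccc1)c1cc(OC)c(OCc2ccccc2)c(OC)c1
F3 | step 3 | (E)-1-[4-(benzyloxy)-3,5-dimethoxyphenyl]-3-(trityloxy)prop-1-ene | COc1cc(/C=C/COC(c2ccccc2)(c2ccccc2)c2ccccc2)cc(OC)c1OCc1ccccc1
F4 | step 3 | (2R,3R)-2-[4-(benzyloxy)-3,5-dimethoxyphenyl]-3-[(trityloxy)methyl]oxirane | C(OC[C@H]1O[C@@H]1c1cc(OC)c(OCc2ccccc2)c(OC)c1)(c1ccccc1)(c1ccccc1)c1ccccc1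
F5 | step 8 | ethyl 3-(4-{[(1S,2R)-1-(benzyloxy)-3-hydroxy-1-(4-hydroxy-3,5-dimethoxyphenyl)propan-2-yl]oxy}-3-methoxyphenyl)propanoate | CCOC(=O)CCc1ccc(O[C@H](CO)[C@@H](OCc2ccccc2)c2cc(OC)c(O)c(OC)c2)c(OC)c1
F6 | step 8 | (2R,3S)-3-(benzyloxy)-3-(4-hydroxy-3,5-dimethoxyphenyl)-2-[4-(3-hydroxypropyl)-2-methoxyphenoxy]propan-1-ol | COc1cc(CCCO)ccc1O[C@H](CO)[C@@H](OCc1ccccc1)c1cc(OC)c(O)c(OC)c1
F7 | step 10 | (1S,2R)-3-[(tert-butyldimethylsilyl)oxy]-1-{4-[(tert-butyldimethylsilyl)oxy]-3,5-dimethoxyphenyl}-2-(4-{3-[(tert-butyldimethylsilyl)oxy]propyl}-2-methoxyphenoxy)propan-1-ol | COc1cc(CCCO[Si](C)(C)C(C)(C)C)ccc1O[C@H](CO[Si](C)(C)C(C)(C)C)[C@@H](O)c1cc(OC)c(O[Si](C)(C)C(C)(C)C)c(OC)c1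
F8 | step 10 | (2R)-3-[(tert-butyldimethylsilyl)oxy]-1-{4-[(tert-butyldimethylsilyl)oxy]-3,5-dimethoxyphenyl}-2-(4-{3-[(tert-butyldimethylsilyl)oxy]propyl}-2-methoxyphenoxy)propan-1-one | COc1cc(CCCO[Si](C)(C)C(C)(C)C)ccc1O[C@H](CO[Si](C)(C)C(C)(C)C)C(=O)c1cc(OC)c(O[Si](C)(C)C(C)(C)C)c(OC)c1
A1 | alternative 1 | 2-diazo-1-{4-[(tert-butyldimethylsilyl)oxy]-3,5-dimethoxyphenyl}ethan-1-one | COc1cc(C(=O)C=[N+]=[N-])cc(OC)c1O[Si](C)(C)C(C)(C)C
A2 | alternative 1 | 4-{3-[(tert-butyldimethylsilyl)oxy]propyl}-2-methoxyphenol | COc1cc(CCCO[Si](C)(C)C(C)(C)C)ccc1O
A3 | alternative 1 | formaldehyde | C=O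
A4 | alternative 1 | (2R)-1-{4-[(tert-butyldimethylsilyl)oxy]-3,5-dimethoxyphenyl}-2-(4-{3-[(tert-butyldimethylsilyl)oxy]propyl}-2-methoxyphenoxy)-3-hydroxypropan-1-one | COc1cc(CCCO[Si](C)(C)C(C)(C)C)ccc1O[C@H](CO)C(=O)c1cc(OC)c(O[Si](C)(C)C(C)(C)C)c(OC)c1
A5 | alternative 2 | ethyl 3-[4-(benzyloxy)-3,5-dimethoxyphenyl]-2-[2-methoxy-4-(3-methoxy-3-oxopropyl)phenoxy]-3-oxopropanoate (racemic) | CCOC(=O)C(Oc1ccc(CCC(=O)OC)cc1OC)C(=O)c1cc(OC)c(OCc2ccccc2)c(OC)c1
A6 | alternative 2 | ethyl (2S,3R)-3-[4-(benzyloxy)-3,5-dimethoxyphenyl]-3-hydroxy-2-[2-methoxy-4-(3-methoxy-3-oxopropyl)phenoxy]propanoate | CCOC(=O)[C@@H](Oc1ccc(CCC(=O)OC)cc1OC)[C@H](O)c1cc(OC)c(OCc2ccccc2)c(OC)c1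
A7 | alternative 2 | (1R,2R)-1-(4-hydroxy-3,5-dimethoxyphenyl)-2-[4-(3-hydroxypropyl)-2-methoxyphenoxy]propane-1,3-diol | COc1cc(CCCO)ccc1O[C@H](CO)[C@H](O)c1cc(OC)c(O)c(OC)c1
A8 | alternative 3 | (4S)-4-benzyl-3-[2-(4-{3-[(tert-butyldimethylsilyl)oxy]propyl}-2-methoxyphenoxy)acetyl]-1,3-oxazolidin-2-one | O=C1OC[C@H](Cc2ccccc2)N1C(=O)COc1ccc(CCCO[Si](C)(C)C(C)(C)C)cc1OC
A9 | alternative 3 | 4-[(tert-butyldimethylsilyl)oxy]-3,5-dimethoxybenzaldehyde | COc1cc(C=O)cc(OC)c1O[Si](C)(C)C(C)(C)C
A10 | alternative 3 | (4S)-4-benzyl-3-[(2S,3R)-3-{4-[(tert-butyldimethylsilyl)oxy]-3,5-dimethoxyphenyl}-3-hydroxy-2-(4-{3-[(tert-butyldimethylsilyl)oxy]propyl}-2-methoxyphenoxy)propanoyl]-1,3-oxazolidin-2-one | O=C1OC[C@H](Cc2ccccc2)N1C(=O)[C@@H](Oc1ccc(CCCO[Si](C)(C)C(C)(C)C)cc1OC)[C@H](O)c1cc(OC)c(O[Si](C)(C)C(C)(C)C)c(OC)c1
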